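**Strategy**

Everything rests on disconnecting the aryl ether bond O1–C8a of ring C. C8a is the one ring A carbon that lies meta to both ring oxygens (on C5 and C7) and ortho, through C4a, to the C4 carbonyl, so a fluorine there is set up for SNAr while the adduct's charge avoids the oxygen-bearing carbons. In the key step a 2-fluoro-6-methoxyaryl methyl ketone that already carries the (R)-lavandulyl chain is formylated, and the enolate oxygen of the β-ketoaldehyde displaces fluoride to close the pyranone as a chromone in one operation. Rhodium-catalysed asymmetric 1,4-arylation then sets C2. A symmetric 2,6-difluorobenzonitrile supplies ring A.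

Key step: step 10

Remarks on the chemistry:
- Flavanone numbering is used (O1, C2, C3, C4, C4a, C5 to C8, C8a). "Lavandulyl" stands for 5-methyl-2-(prop-1-en-2-yl)hex-4-en-1-yl.
- The lavandulyl stereocentre keeps one spatial arrangement throughout. Its descriptor changes from S (compounds 7 to 9 and 14) to R (from 15 on) only because the CH2 substituent falls below isopropenyl in CIP priority once iodine or zinc is replaced by aryl carbon.
- The facial sense of step 11 is assigned by analogy with the cyclohexenone model for rhodium/biaryl bisphosphine arylations; the antipodal ligand would be used if the sense proved opposite.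

**Route**

Step 1
Reactants: 1 (4S)-4-benzyl-1,3-oxazolidin-2-one; 2 3-methylbut-2-enoyl chloride
Product: 4 (4S)-4-benzyl-3-(3-methylbut-2-enoyl)-1,3-oxazolidin-2-one, via lithium oxazolidinide 3 (not isolated)
Conditions: n-BuLi, THF, −78 °C; then 2, −78 → 0 °C
Reagents that add atoms: none
Why: N-acylation of the lithiated Evans auxiliary by the acid chloride should proceed cleanly, and no stereocentre is formed.

Step 2
Reactants: 4 (4S)-4-benzyl-3-(3-methylbut-2-enoyl)-1,3-oxazolidin-2-one; 5 1-bromo-3-methylbut-2-ene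
Product: 7 (4S)-4-benzyl-3-[(2S)-5-methyl-2-(prop-1-en-2-yl)hex-4-enoyl]-1,3-oxazolidin-2-one, via sodium dienolate 6 (not isolated)
Conditions: NaN(SiMe3)2, THF, −78 °C; then 5, −78 → −40 °C; AcOH quench at −78 °C
Reagents that add atoms: none
Why: Evans asymmetric alkylation in its deconjugative form, in which γ-deprotonation gives the chelated Z-dienolate and prenyl bromide attacks the α-carbon on the face opposite the benzyl group, should set the (2S) centre that becomes the lavandulyl stereocentre.

Step 3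
Reactants: 7 (4S)-4-benzyl-3-[(2S)-5-methyl-2-(prop-1-en-2-yl)hex-4-enoyl]-1,3-oxazolidin-2-one
Product: 8 (2S)-5-methyl-2-(prop-1-en-2-yl)hex-4-en-1-ol
Conditions: LiBH4, MeOH (1 equiv), Et2O, 0 °C
Reagents that add atoms: none
Why: Reductive cleavage of the N-acyl oxazolidinone by LiBH4 should give the primary alcohol and free the auxiliary without touching the α-centre or the alkenes.

Step 4
Reactants: 8 (2S)-5-methyl-2-(prop-1-en-2-yl)hex-4-en-1-ol
Product: 9 (3S)-3-(iodomethyl)-2,6-dimethylhepta-1,5-diene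
Conditions: I2, PPh3, imidazole, CH2Cl2, 0 °C → rt
Reagents that add atoms: iodine (II)
Why: Appel-type (Garegg–Samuelsson) iodination of a primary alcohol should leave the neighbouring stereocentre untouched.

Step 5
Reactants: 10 2,6-difluoro-4-hydroxybenzonitrile
Product: 11 2,6-difluoro-4-(methoxymethoxy)benzonitrile
Conditions: MOMCl, i-Pr2NEt, CH2Cl2, 0 °C → rt
Reagents that add atoms: chloromethyl methyl ether (COCCl)
Why: O-alkylation of the acidic phenol (Williamson-type MOM protection) masks the C7 oxygen for the organometallic and SNAr steps.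

Step 6
Reactants: 11 2,6-difluoro-4-(methoxymethoxy)benzonitrile
Product: 13 2,6-difluoro-3-iodo-4-(methoxymethoxy)benzonitrile, via arylmagnesium chloride 12 (not isolated)
Conditions: TMPMgCl·LiCl, THF, −20 °C; then I2, −20 → 0 °C
Reagents that add atoms: iodine (II)
Why: Directed magnesiation with the Knochel–Hauser base at the C–H flanked by F and OMOM (the two such positions are equivalent by symmetry and the nitrile is tolerated), followed by iodinolysis, should give a single iodide.

Step 7
Reactants: 9 (3S)-3-(iodomethyl)-2,6-dimethylhepta-1,5-diene; 13 2,6-difluoro-3-iodo-4-(methoxymethoxy)benzonitrile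
Product: 15 2,6-difluoro-4-(methoxymethoxy)-3-[(2R)-lavandulyl]benzonitrile, via lavandulylzinc iodide 14 (not isolated)
Conditions: 9, Zn dust (activated), LiCl, THF, 40 °C; then 13, Pd(OAc)2 (2 mol%), SPhos (4 mol%), THF, rt → 45 °C
Reagents that add atoms: none
Why: Negishi sp3–sp2 cross-coupling of the primary alkylzinc with the electron-poor aryl iodide should work because SPhos favours reductive elimination over β-hydride elimination, so the adjacent stereocentre is retained.

Step 8
Reactants: 15 2,6-difluoro-4-(methoxymethoxy)-3-[(2R)-lavandulyl]benzonitrile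
Product: 16 2-fluoro-6-methoxy-4-(methoxymethoxy)-3-[(2R)-lavandulyl]benzonitrile
Conditions: NaOMe (1.05 equiv), MeOH/THF, 0 °C
Reagents that add atoms: sodium methoxide (C[O-].[Na+])
Why: SNAr by methoxide on the nitrile-activated difluoride should take the fluorine next to C–H in preference to the one shielded by the lavandulyl methylene, and the first methoxy group slows a second substitution.

Step 9
Reactants: 16 2-fluoro-6-methoxy-4-(methoxymethoxy)-3-[(2R)-lavandulyl]benzonitrile
Product: 18 1-{2-fluoro-6-methoxy-4-(methoxymethoxy)-3-[(2R)-lavandulyl]phenyl}ethan-1-one, via bromomagnesium ketimide 17 (not isolated)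
Conditions: MeMgBr, CuBr (5 mol%), THF, 60 °C; then 1 M aq HCl, 0 °C → rt (short contact)
Reagents that add atoms: methylmagnesium bromide (C[Mg]Br); water (O)
Why: Copper-catalysed Grignard addition to the hindered nitrile stops at the ketimide, which brief aqueous acid hydrolyses to the methyl ketone while the MOM ether survives.

Step 10
Reactants: 18 1-{2-fluoro-6-methoxy-4-(methoxymethoxy)-3-[(2R)-lavandulyl]phenyl}ethan-1-one
Product: 20 5-methoxy-7-(methoxymethoxy)-8-[(2R)-lavandulyl]-4H-chromen-4-one, via sodium 3-oxopropenolate 19 (not isolated)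
Conditions: NaH (1.2 equiv), HCO2Et (5 equiv), THF, 0 °C → rt; then solvent switch to DMF, 80 °C
Reagents that add atoms: ethyl formate (CCOC=O)
Why: Crossed Claisen formylation of the methyl ketone gives the Z-configured sodium 3-oxoprop-1-en-1-olate 19, whose terminal oxygen adds to C8a ipso to fluorine; the Meisenheimer adduct, with its charge on C4a/C4=O, C6 and C8 and none on the oxygen-bearing C5 and C7, then loses fluoride (addition–elimination SNAr). The closest known reaction type is the base-induced cyclisation of 1-(2-fluoroaryl)-1,3-dicarbonyl compounds to chromones and flavones. Ring C closes in a six-membered mode, 6-exo-trig with respect to the arene π-bond C8a=C8 or, seen as addition–elimination on the vinylogous acyl fluoride O=C4–C4a=C8a–F, 6-endo-trig. No stereocentre is formed. The step needs O- over C-attack of the ambident enolate, which geometry enforces (C-attack would close a four-membered ring), and attack at C8a–F instead of C5–OMe, which the far better nucleofugality and activating effect of fluorine should secure; the second fluorine was already replaced in step 8, so no other halogen site competes.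

Step 11
Reactants: 20 5-methoxy-7-(methoxymethoxy)-8-[(2R)-lavandulyl]-4H-chromen-4-one; 21 [4-(methoxymethoxy)phenyl]boronic acid
Product: 22 (2S)-5-methoxy-7-(methoxymethoxy)-2-[4-(methoxymethoxy)phenyl]-8-[(2R)-lavandulyl]-2,3-dihydro-4H-chromen-4-one
Conditions: [Rh(OH)(cod)]2 (2.5 mol%), (S)-MeO-F12-BIPHEP (5.5 mol%), CH2Cl2/H2O, 30 °C
Reagents that add atoms: none
Why: Rhodium-catalysed asymmetric 1,4-addition of an arylboronic acid to a chromone (Hayashi–Miyaura type) with an electron-poor (S)-biaryl bisphosphine should deliver the aryl group to the C2 face that gives (2S), as (S)-biaryl bisphosphines give (S)-3-arylcyclohexanones, under catalyst control with no influence from the remote lavandulyl centre.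

Step 12
Reactants: 22 (2S)-5-methoxy-7-(methoxymethoxy)-2-[4-(methoxymethoxy)phenyl]-8-[(2R)-lavandulyl]-2,3-dihydro-4H-chromen-4-one
Product: 23 kushenol U
Conditions: 3 M aq HCl, MeOH, 40 °C
Reagents that add atoms: none
Why: Acid-catalysed cleavage of both MOM acetals should free the C7 and C4' phenols, since the flavanone centre is configurationally stable to acid and the mild conditions spare the two alkenes.

**Compound list**

1 | (4S)-4-benzyl-1,3-oxazolidin-2-one | O=C1N[C@@H](Cc2ccccc2)CO1 | starting material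
2 | 3-methylbut-2-enoyl chloride | CC(C)=CC(=O)Cl | starting material
3 | lithium salt of (4S)-4-benzyl-1,3-oxazolidin-2-one (N-lithio) | [Li]N1[C@@H](Cc2ccccc2)COC1=O | intermediate
4 | (4S)-4-benzyl-3-(3-methylbut-2-enoyl)-1,3-oxazolidin-2-one | CC(C)=CC(=O)N1[C@@H](Cc2ccccc2)COC1=O | intermediate
5 | 1-bromo-3-methylbut-2-ene (prenyl bromide) | CC(C)=CCBr | starting material
6 | sodium (Z)-dienolate of 4 | C=C(C)/C=C(\O[Na])N1[C@@H](Cc2ccccc2)COC1=O | intermediate
7 | (4S)-4-benzyl-3-[(2S)-5-methyl-2-(prop-1-en-2-yl)hex-4-enoyl]-1,3-oxazolidin-2-one | C=C(C)[C@H](CC=C(C)C)C(=O)N1[C@@H](Cc2ccccc2)COC1=O | intermediate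
8 | (2S)-5-methyl-2-(prop-1-en-2-yl)hex-4-en-1-ol ((S)-lavandulol) | C=C(C)[C@H](CC=C(C)C)CO | intermediate
9 | (3S)-3-(iodomethyl)-2,6-dimethylhepta-1,5-diene ((S)-lavandulyl iodide) | C=C(C)[C@H](CC=C(C)C)CI | intermediate
10 | 2,6-difluoro-4-hydroxybenzonitrile | N#Cc1c(F)cc(O)cc1F | starting material
11 | 2,6-difluoro-4-(methoxymethoxy)benzonitrile | COCOc1cc(F)c(C#N)c(F)c1 | intermediate
12 | [3-cyano-2,4-difluoro-6-(methoxymethoxy)phenyl]magnesium chloride | COCOc1cc(F)c(C#N)c(F)c1[Mg]Cl | intermediate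
13 | 2,6-difluoro-3-iodo-4-(methoxymethoxy)benzonitrile | COCOc1cc(F)c(C#N)c(F)c1I | intermediate
14 | [(2S)-5-methyl-2-(prop-1-en-2-yl)hex-4-en-1-yl]zinc iodide | C=C(C)[C@H](CC=C(C)C)C[Zn]I | intermediate
15 | 2,6-difluoro-4-(methoxymethoxy)-3-[(2R)-5-methyl-2-(prop-1-en-2-yl)hex-4-en-1-yl]benzonitrile | C=C(C)[C@H](CC=C(C)C)Cc1c(OCOC)cc(F)c(C#N)c1F | intermediate
16 | 2-fluoro-6-methoxy-4-(methoxymethoxy)-3-[(2R)-5-methyl-2-(prop-1-en-2-yl)hex-4-en-1-yl]benzonitrile | C=C(C)[C@H](CC=C(C)C)Cc1c(OCOC)cc(OC)c(C#N)c1F | intermediate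
17 | bromomagnesium ketimide of 18 (N-magnesio imine) | C=C(C)[C@H](CC=C(C)C)Cc1c(OCOC)cc(OC)c(C(C)=N[Mg]Br)c1F | intermediate
18 | 1-{2-fluoro-6-methoxy-4-(methoxymethoxy)-3-[(2R)-5-methyl-2-(prop-1-en-2-yl)hex-4-en-1-yl]phenyl}ethan-1-one | C=C(C)[C@H](CC=C(C)C)Cc1c(OCOC)cc(OC)c(C(C)=O)c1F | intermediate
19 | sodium (1Z)-3-{2-fluoro-6-methoxy-4-(methoxymethoxy)-3-[(2R)-5-methyl-2-(prop-1-en-2-yl)hex-4-en-1-yl]phenyl}-3-oxoprop-1-en-1-olate | C=C(C)[C@H](CC=C(C)C)Cc1c(OCOC)cc(OC)c(C(=O)/C=C\O[Na])c1F | intermediate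
20 | 5-methoxy-7-(methoxymethoxy)-8-[(2R)-5-methyl-2-(prop-1-en-2-yl)hex-4-en-1-yl]-4H-chromen-4-one | C=C(C)[C@H](CC=C(C)C)Cc1c(OCOC)cc(OC)c2c(=O)ccoc12 | intermediate
21 | [4-(methoxymethoxy)phenyl]boronic acid | COCOc1ccc(B(O)O)cc1 | starting material
22 | (2S)-5-methoxy-7-(methoxymethoxy)-2-[4-(methoxymethoxy)phenyl]-8-[(2R)-5-methyl-2-(prop-1-en-2-yl)hex-4-en-1-yl]-2,3-dihydro-4H-chromen-4-one | C=C(C)[C@H](CC=C(C)C)Cc1c(OCOC)cc(OC)c2c1O[C@H](c1ccc(OCOC)cc1)CC2=O | intermediate
23 | kushenol U, (2S)-7-hydroxy-2-(4-hydroxyphenyl)-5-methoxy-8-[(2R)-5-methyl-2-(prop-1-en-2-yl)hex-4-en-1-yl]-2,3-dihydro-4H-chromen-4-one | C=C(C)[C@H](CC=C(C)C)Cc1c(O)cc(OC)c2c1O[C@H](c1ccc(O)cc1)CC2=O | target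

**Step count**

Total steps: 12. Longest linear sequence: 10 steps (steps 1 to 4, then 7 to 12).

**Steps most likely to fail, with fallbacks**

Step 10 (key step). The delocalised enolate oxygen may add too slowly to the hindered C8a, so that intermolecular attack by ethoxide, or attack at C5 with loss of methoxide, takes over. The fallback sets out from 16 and comes back at 22, and uses a full alkoxide at the diol oxidation level, where no enolisable β-hydroxy ketone meets base.
- i-Bu2AlH (toluene, −78 °C, aqueous work-up) reduces the nitrile to 2-fluoro-6-methoxy-4-(methoxymethoxy)-3-[(2R)-lavandulyl]benzaldehyde F1.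
- Lithium 1-[4-(methoxymethoxy)phenyl]ethen-1-olate F2, made from 1-[4-(methoxymethoxy)phenyl]ethan-1-one and LiN(i-Pr)2 in THF at −78 °C, adds to it to give 3-aryl-3-hydroxy-1-[4-(methoxymethoxy)phenyl]propan-1-one F3 as both carbinol epimers.
- Transfer hydrogenation of the aryl ketone with RuCl[(S,S)-TsDPEN](p-cymene) and HCO2H/Et3N should give the (1S)-configured 1-[4-(methoxymethoxy)phenyl]-3-arylpropane-1,3-diol F4 under catalyst control.
- NaH in THF/DMF at 60 °C then closes ring C by SNAr of the distal alkoxide at C8a (the proximal alkoxide could only form a four-membered ring) to the (2S)-flavan-4-ol F5.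
- Dess–Martin periodinane oxidises the C4 carbinol to 22.

Step 11. Insertion of the electron-rich, 8-substituted chromone into the aryl–rhodium bond may be sluggish, protodeboronation may outrun it, or facial selectivity may be poor. The fallback sets out from 20 and comes back at 22, and replaces catalytic asymmetric arylation by unselective arylation followed by epimer-selective reduction.
- [4-(Methoxymethoxy)phenyl]magnesium bromide F6, from 1-bromo-4-(methoxymethoxy)benzene and Mg, with CuBr·SMe2 (cat.) and Me3SiCl in THF at −78 °C adds to C2 without stereocontrol to give the 4-(trimethylsilyloxy)-2H-chromene F7.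
- Aqueous work-up hydrolyses it to the C2-epimeric flavanones F8.
- Transfer hydrogenation with RuCl[(R,R)-TsDPEN](p-cymene) and HCO2H/Et3N should reduce only the (2R)-epimer, to the cis-(2R,4R)-flavan-4-ol F9; the unreacted (2S)-ketone 22 is separated from this alcohol by chromatography.

Step 8. Methoxide may discriminate too little between the two C–F bonds. The fallback sets out from 11 and comes back at 16, and moves the methoxylation ahead of the lavandulyl group so that regiocontrol rests on C–H acidity instead of on sterics.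
- NaOMe on the symmetric 11 gives 2-fluoro-6-methoxy-4-(methoxymethoxy)benzonitrile F10 with no regiochemical choice.
- TMPMgCl·LiCl then metalates the C–H next to fluorine (more acidic than the one next to methoxy) to [3-cyano-2-fluoro-4-methoxy-6-(methoxymethoxy)phenyl]magnesium chloride F11.
- I2 gives 2-fluoro-3-iodo-6-methoxy-4-(methoxymethoxy)benzonitrile F12.
- Negishi coupling with 14 under the conditions of step 7 gives 16.

**Further compounds**

F1 | step 10 | 2-fluoro-6-methoxy-4-(methoxymethoxy)-3-[(2R)-5-methyl-2-(prop-1-en-2-yl)hex-4-en-1-yl]benzaldehyde | C=C(C)[C@H](CC=C(C)C)Cc1c(OCOC)cc(OC)c(C=O)c1F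
F2 | step 10 | lithium 1-[4-(methoxymethoxy)phenyl]ethen-1-olate | [Li]OC(=C)c1ccc(OCOC)cc1
F3 | step 10 | 3-{2-fluoro-6-methoxy-4-(methoxymethoxy)-3-[(2R)-5-methyl-2-(prop-1-en-2-yl)hex-4-en-1-yl]phenyl}-3-hydroxy-1-[4-(methoxymethoxy)phenyl]propan-1-one (both carbinol epimers) | C=C(C)[C@H](CC=C(C)C)Cc1c(OCOC)cc(OC)c(C(O)CC(=O)c2ccc(OCOC)cc2)c1F
F4 | step 10 | (1S)-3-{2-fluoro-6-methoxy-4-(methoxymethoxy)-3-[(2R)-5-methyl-2-(prop-1-en-2-yl)hex-4-en-1-yl]phenyl}-1-[4-(methoxymethoxy)phenyl]propane-1,3-diol (both C3 epimers) | C=C(C)[C@H](CC=C(C)C)Cc1c(OCOC)cc(OC)c(C(O)C[C@H](O)c2ccc(OCOC)cc2)c1F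
F5 | step 10 | (2S)-5-methoxy-7-(methoxymethoxy)-2-[4-(methoxymethoxy)phenyl]-8-[(2R)-5-methyl-2-(prop-1-en-2-yl)hex-4-en-1-yl]-3,4-dihydro-2H-chromen-4-ol (both C4 epimers) | C=C(C)[C@H](CC=C(C)C)Cc1c(OCOC)cc(OC)c2c1O[C@H](c1ccc(OCOC)cc1)CC2O
F6 | step 11 | [4-(methoxymethoxy)phenyl]magnesium bromide | COCOc1ccc([Mg]Br)cc1
F7 | step 11 | 5-methoxy-7-(methoxymethoxy)-2-[4-(methoxymethoxy)phenyl]-8-[(2R)-5-methyl-2-(prop-1-en-2-yl)hex-4-en-1-yl]-4-(trimethylsilyloxy)-2H-chromene (both C2 epimers) | C=C(C)[C@H](CC=C(C)C)Cc1c(OCOC)cc(OC)c2c1OC(c1ccc(OCOC)cc1)C=C2O[Si](C)(C)C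
F8 | step 11 | 5-methoxy-7-(methoxymethoxy)-2-[4-(methoxymethoxy)phenyl]-8-[(2R)-5-methyl-2-(prop-1-en-2-yl)hex-4-en-1-yl]-2,3-dihydro-4H-chromen-4-one (both C2 epimers) | C=C(C)[C@H](CC=C(C)C)Cc1c(OCOC)cc(OC)c2c1OC(c1ccc(OCOC)cc1)CC2=O
F9 | step 11 | (2R,4R)-5-methoxy-7-(methoxymethoxy)-2-[4-(methoxymethoxy)phenyl]-8-[(2R)-5-methyl-2-(prop-1-en-2-yl)hex-4-en-1-yl]-3,4-dihydro-2H-chromen-4-ol | C=C(C)[C@H](CC=C(C)C)Cc1c(OCOC)cc(OC)c2c1O[C@@H](c1ccc(OCOC)cc1)C[C@H]2O
F10 | step 8 | 2-fluoro-6-methoxy-4-(methoxymethoxy)benzonitrile | COCOc1cc(F)c(C#N)c(OC)c1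
F11 | step 8 | [3-cyano-2-fluoro-4-methoxy-6-(methoxymethoxy)phenyl]magnesium chloride | COCOc1cc(OC)c(C#N)c(F)c1[Mg]Cl
F12 | step 8 | 2-fluoro-3-iodo-6-methoxy-4-(methoxymethoxy)benzonitrile | COCOc1cc(OC)c(C#N)c(F)c1I
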